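Start from a leftover: take the ratio of side product to target, both as fractions of the substrate charged (the selectivity), remove whatever grows with the substrate load, and see what stays.

common to all: gas 0.16 mM (held)
- south-east: substrate 1 mM; free catalyst 1.3 µM; run made earlier
- west: substrate 4 mM; free catalyst 1.3 µM; run made earlier
- north-west: substrate 2 mM; free catalyst 2 µM; run made earlier
- flask: substrate 2.0 mM; free catalyst 1.3 µM; time 1.5 h

| run | time / min | side product / % | target / % |
|---|---|---|---|
| south-east | 20.0 | 46.9 | 53.3 |
| south-east | 40.0 | 47.7 | 53.4 |
| south-east | 60.0 | 45.8 | 53.5 |
| south-east | 80.0 | 46.4 | 52.3 |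
| south-east | 120 | 46.9 | 52.2 |
| west | 8.00 | 57.0 | 41.3 |
| west | 15.0 | 55.8 | 45.5 |
| west | 30.0 | 56.3 | 45.5 |
| west | 60.0 | 55.8 | 43.8 |
| west | 120 | 57.6 | 43.5 |
| north-west | 20.0 | 43.2 | 58.2 |
| north-west | 40.0 | 41.6 | 57.1 |
| north-west | 60.0 | 43.2 | 58.8 |
| north-west | 80.0 | 42.3 | 59.1 |
| north-west | 120 | 41.4 | 58.9 |

(each reading ± 1 percentage point)

* ratio of side product to target at 4.0 s
* ratio of side product to target at 1.5 h

- at the start none of reagent is dissolved
- steps under discussion: substrate + free catalyst <-> free catalyst + open intermediate; free catalyst + open intermediate <-> catalyst intermediate; reagent + catalyst intermediate -> free catalyst + target; open intermediate -> side product; gas <-> reagent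

Pooling the readings of each run, the south-east run gives a ratio of 0.883 and the west run 1.29, both at free catalyst 1.3 µM. Drawn as a straight line in the charge, this is a rise of 0.135 /mM, which I call the load correction. Taking the load off the south-east ratio along that line leaves 0.748, a reckoned leftover and not a run.

Two people now stand at the board. The first holds that time matters: no reagent is dissolved at the start, so in her view the ratio begins high and falls. She points to the first west reading, at 8.00 min, which gives 1.38, higher than the pooled 1.29. The second holds that the charge matters and time does not: leftover plus correction gives 1.02 for the flask, early and late alike. He points to the first south-east reading, at 20.0 min, which gives 0.880 against the pooled 0.883. Neither reading reaches 4.0 s, so his early number is a commitment, and it is the one I make.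

The forecast takes the first side, since “dissolved reagent is still building from zero”: 3.8 at 4.0 s and 1.03 at 1.5 h.

The flask gives 1.04 at 4.0 s and 1.04 at 1.5 h.

    substrate + free catalyst ⇌ free catalyst + open intermediate (K = 4.70, k = 23700 /M/s)
    free catalyst + open intermediate ⇌ catalyst intermediate (K = 1600 /M, k = 8.37 × 10⁵ /M/s)
    reagent + catalyst intermediate → free catalyst + target (k = 1.44 × 10⁵ /M/s)
    open intermediate → side product (k = 0.0333 /s)
    gas ⇌ reagent, rate k5*(csat - [reagent]) (kL = 0.869 /s)

The uptake of gas as reagent, taken by itself, has a time of 1.15 s, shorter than 4.0 s, and the first speaker's picture of a reagent still filling belongs to times inside that span. The flask's ratio stands 0.292 above the leftover, and the load correction gives 0.270 for its 2.0 mM.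

For the neighbour charged with 5.0 mM of substrate, the same line gives 1.42. The computed ratio there at 1.5 h is 1.40.

The numbers in the tables stem from a simulated flask for an exercise, and the scatter is random.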